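**Plan**
- Retrosynthetic cuts: ring B at C1–O2 and C3–C4; the side chain at C1'=C2' and C3'=C4'; C5–Cl; ring A at C4a–C5, C5–C6, C7–C8 and C8–C8a; the oxolane at its C5–CH3 bond.
- Enabling feature: ring A (C4a, C5, C6, C7, C8, C8a) bears oxygen on C6 and C8 with C7–H between them, the C4 carbon on C4a and the C1 carboxyl carbon on C8a. A ketene carbonyl (C8), an ynol ether (C7, C6), a former diazo carbon (C5) and a β-methyl enoate (C4a, C8a) assemble this pattern in one benzannulation.
- Forward order: ring A is built first from acyclic pieces, chlorinated at C5 and reprotected. The oxolane ring is carried over from a pentose and lengthened by two olefinations. The C4 methyl group is then acylated by the dienamide carbonyl (C3), and ring B closes last by enol lactonization.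
- Stereochemistry: oxolane C2 and C3 are C4 and C3 of 2-deoxy-L-ribose. Oxolane C5 comes from substrate-controlled hydride delivery to a cyclic oxocarbenium ion. Both E double bonds come from stabilized phosphorus reagents.

Key step: step 3

Remark: unprimed locants C1–C8a follow the isocoumarin numbering of the target and primed locants the butadienyl chain counted from C3; the oxolane is numbered O1, C2 (chain), C3 (oxygen), C4, C5 (methyl); TBS = tert-butyldimethylsilyl, TIPS = triisopropylsilyl; ethoxyacetylene is used as its commercial hexane solution.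

**Step 1**
Reactants: 1 2,3-butanedione; 2 methyl (triphenylphosphoranylidene)acetate
Product: 3 methyl (E)-3-methyl-4-oxopent-2-enoate
Conditions: 1 (3 equiv), CH2Cl2, 0 °C → rt
Reagents that add atoms: none
Why: Wittig olefination with a stabilized ylide; the excess of the symmetrical diketone restricts the reaction to one carbonyl group, and the ester is placed trans to the acetyl group (E), as is usual for this ylide with 1,2-diketones.

**Step 2**
Reactants: 3 methyl (E)-3-methyl-4-oxopent-2-enoate
Product: 5 methyl (E)-5-diazo-3-methyl-4-oxopent-2-enoate, via trifluoroacetyl ketone 4 (not isolated)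
Conditions: LiN(SiMe3)2, THF, −78 °C; CF3CO2CH2CF3; aq HCl work-up; then MeSO2N3, Et3N, H2O, MeCN, rt
Reagents that add atoms: methanesulfonyl azide, CS(=O)(=O)N=[N+]=[N-]; 2,2,2-trifluoroethyl trifluoroacetate, O=C(OCC(F)(F)F)C(F)(F)F (its CF3CO group is found only in 4)
Why: Detrifluoroacetylative diazo transfer (Claisen-type trifluoroacetylation followed by Regitz transfer): the amide base removes a proton from the acetyl CH3, the only α-position of the ketone, the activated 1,3-diketone 4 accepts the diazo group from the sulfonyl azide and sheds CF3CO as the N-sulfonyl amide, and the acceptor alkene never meets diazomethane.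

**Step 3**
Reactants: 5 methyl (E)-5-diazo-3-methyl-4-oxopent-2-enoate; 6 ethoxyacetylene
Product: 11 methyl 4-ethoxy-2-hydroxy-6-methylbenzoate, via vinylketene 7 (not isolated), via vinylcyclobutenone 8 (not isolated), via dienylketene 9 (not isolated), via cyclohexadienone 10 (not isolated)
Conditions: 6 (3 equiv), ClCH2CH2Cl, hν (254 nm, quartz), rt; then 80 °C (sealed tube)
Reagents that add atoms: none
Why: This is the Danheiser benzannulation in its diazo ketone form: light expels N2 from 5 and the alkenyl group shifts from the carbonyl carbon to the diazo carbon (Wolff rearrangement, new C4a–C5 bond) to give vinylketene 7. The polarized ynol ether 6 adds in a [2+2] sense, its nucleophilic CH carbon (C7) bonding to the ketene carbonyl carbon (C8) and its oxygen-bearing carbon (C6) to C5, which closes the transient four-membered ring of 8 and fixes the 1,3-relationship of the two oxygens. Heating opens 8 reversibly by conrotatory four-electron electrocyclic cleavage of C5–C8, and only isomer 9, with ketene and enoate on the same side of C5=C6, can react further, so the equilibrium drains through it. Ring A then closes by disrotatory six-electron electrocyclization (C8–C8a bond) to dienone 10, and enolization to the hydrogen-bonded salicylate 11 makes the cascade irreversible. No stereocentre survives (those of 8 and 10 are erased), so the selectivities needed are the [2+2] regiochemistry, secured by the ethoxy group, and an unhindered closing terminus, secured by the E enoate that turns CO2Me outward. The excess of 6 keeps the ketene from being intercepted by phenol already formed.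

**Step 4**
Reactants: 11 methyl 4-ethoxy-2-hydroxy-6-methylbenzoate
Product: 12 methyl 3-chloro-4-ethoxy-6-hydroxy-2-methylbenzoate
Conditions: SO2Cl2 (1.05 equiv), CH2Cl2, 0 °C
Reagents that add atoms: sulfuryl chloride, O=S(=O)(Cl)Cl
Why: Electrophilic aromatic chlorination: C5 is para to the free C8 hydroxyl and ortho to the C6 ethoxy group whereas C7 is wedged between two oxygen substituents, and orsellinate-type esters and aldehydes are known to accept their first chlorine from SO2Cl2 at this position.

**Step 5**
Reactants: 12 methyl 3-chloro-4-ethoxy-6-hydroxy-2-methylbenzoate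
Product: 13 methyl 3-chloro-4,6-dihydroxy-2-methylbenzoate
Conditions: BBr3, CH2Cl2, −78 → 0 °C; then H2O
Reagents that add atoms: none
Why: Lewis acid ether cleavage: BBr3 binds the aryl ethyl ether oxygen and bromide removes the ethyl group by SN2, while the chelated methyl ester and the aryl chloride persist at or below 0 °C; the exchange is made here because no later intermediate would tolerate it.

**Step 6**
Reactants: 13 methyl 3-chloro-4,6-dihydroxy-2-methylbenzoate
Product: 14 methyl 3-chloro-2-methyl-4,6-bis[(triisopropylsilyl)oxy]benzoate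
Conditions: iPr3SiOTf, 2,6-lutidine, CH2Cl2, 0 °C → rt
Reagents that add atoms: triisopropylsilyl triflate, CC(C)[Si](OS(=O)(=O)C(F)(F)F)(C(C)C)C(C)C
Why: O-Silylation with the silyl triflate overcomes the hydrogen bond between the C8 hydroxyl and the ester, and the bulky aryl TIPS ethers carry no acidic proton, resist amide bases, DBU and methanol, and are unlikely to migrate, yet fall to fluoride at the end.

**Step 7**
Reactants: 15 2-deoxy-L-ribose
Product: 16 (4R,5S)-4-hydroxy-5-(hydroxymethyl)oxolan-2-one (2-deoxy-L-ribono-1,4-lactone)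
Conditions: Br2, H2O, rt
Reagents that add atoms: none
Why: Bromine-water oxidation of the furanose hemiacetal, the standard aldose to aldonolactone conversion, gives the 1,4-lactone and leaves both carbinol centres untouched.

**Step 8**
Reactants: 16 (4R,5S)-4-hydroxy-5-(hydroxymethyl)oxolan-2-one
Product: 17 (4R,5S)-4-[(tert-butyldimethylsilyl)oxy]-5-{[(tert-butyldimethylsilyl)oxy]methyl}oxolan-2-one
Conditions: TBSCl, imidazole, DMF, rt
Reagents that add atoms: tert-butyldimethylsilyl chloride, CC(C)(C)[Si](C)(C)Cl
Why: Imidazole-promoted silylation protects the primary and the secondary hydroxyl group in one operation, as is routine for 2-deoxyribonolactone.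

**Step 9**
Reactants: 17 (4R,5S)-4-[(tert-butyldimethylsilyl)oxy]-5-{[(tert-butyldimethylsilyl)oxy]methyl}oxolan-2-one
Product: 18 (4R,5S)-4-[(tert-butyldimethylsilyl)oxy]-5-{[(tert-butyldimethylsilyl)oxy]methyl}-2-methyloxolan-2-ol (mixture at C2)
Conditions: MeLi (1.1 equiv), THF, −78 °C; then AcOH
Reagents that add atoms: methyllithium, [Li]C
Why: Mono-addition of an organolithium reagent to a γ-lactone: at −78 °C the adduct stays at the hemiketal oxidation level, so a second addition is avoided, and the undefined hemiketal centre is erased in the next step.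

**Step 10**
Reactants: 18 (4R,5S)-4-[(tert-butyldimethylsilyl)oxy]-5-{[(tert-butyldimethylsilyl)oxy]methyl}-2-methyloxolan-2-ol
Product: 20 (2S,3R,5R)-3-[(tert-butyldimethylsilyl)oxy]-2-{[(tert-butyldimethylsilyl)oxy]methyl}-5-methyloxolane, via oxocarbenium ion 19 (not isolated)
Conditions: Et3SiH, BF3·OEt2, CH2Cl2, −78 °C
Reagents that add atoms: none
Why: Ionic hydrogenation of a hemiketal (reductive C-glycoside synthesis): BF3 ionizes 18 to 19 and the silane attacks from inside the envelope conformer that holds the C3 silyloxy group pseudoaxial, that is syn to this group, so the new oxolane C5 centre should be R with the methyl group cis to the C2 side chain, the same sense as in β-C-glycosides made from 2-deoxyribonolactones.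

**Step 11**
Reactants: 20 (2S,3R,5R)-3-[(tert-butyldimethylsilyl)oxy]-2-{[(tert-butyldimethylsilyl)oxy]methyl}-5-methyloxolane
Product: 21 {(2S,3R,5R)-3-[(tert-butyldimethylsilyl)oxy]-5-methyloxolan-2-yl}methanol
Conditions: CF3CO2H/H2O/THF (1:1:4), 0 °C
Reagents that add atoms: none
Why: Acid-catalysed desilylation discriminates on steric grounds, the primary silyl ether being cleaved well before the secondary one, as is routine for 3',5'-bis-silylated 2'-deoxynucleosides.

**Step 12**
Reactants: 21 {(2S,3R,5R)-3-[(tert-butyldimethylsilyl)oxy]-5-methyloxolan-2-yl}methanol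
Product: 22 (2R,3R,5R)-3-[(tert-butyldimethylsilyl)oxy]-5-methyloxolane-2-carbaldehyde
Conditions: Dess–Martin periodinane, CH2Cl2, 0 °C → rt; used without chromatography
Reagents that add atoms: none
Why: Dess–Martin oxidation stops at the aldehyde under essentially neutral conditions, so the α-oxygenated C2 centre (spatially unchanged, descriptor R only through the priority change) is not epimerized and the β-silyloxy group is not eliminated.

**Step 13**
Reactants: 22 (2R,3R,5R)-3-[(tert-butyldimethylsilyl)oxy]-5-methyloxolane-2-carbaldehyde; 23 (triphenylphosphoranylidene)acetaldehyde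
Product: 24 (E)-3-{(2S,3R,5R)-3-[(tert-butyldimethylsilyl)oxy]-5-methyloxolan-2-yl}prop-2-enal
Conditions: 23 (1.05 equiv), PhMe, 60 °C
Reagents that add atoms: none
Why: Wittig reaction with the stabilized formyl ylide is E-selective and base-free, which spares the epimerizable aldehyde, and the α-alkoxy aldehyde is more electrophilic than the enal formed, so a second homologation is held back.

**Step 14**
Reactants: 24 (E)-3-{(2S,3R,5R)-3-[(tert-butyldimethylsilyl)oxy]-5-methyloxolan-2-yl}prop-2-enal; 25 diethyl {2-[methoxy(methyl)amino]-2-oxoethyl}phosphonate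
Product: 26 (2E,4E)-5-{(2S,3R,5R)-3-[(tert-butyldimethylsilyl)oxy]-5-methyloxolan-2-yl}-N-methoxy-N-methylpenta-2,4-dienamide
Conditions: LiCl, DBU, MeCN, 0 °C → rt
Reagents that add atoms: none
Why: Horner–Wadsworth–Emmons olefination under Masamune–Roush conditions: the lithium-chelated phosphonoacetamide is deprotonated by a mild amidine base, the enal with its vinylogously acidic oxolane C2–H is not enolized, and the stabilized anion gives the E alkene.

**Step 15**
Reactants: 14 methyl 3-chloro-2-methyl-4,6-bis[(triisopropylsilyl)oxy]benzoate; 26 (2E,4E)-5-{(2S,3R,5R)-3-[(tert-butyldimethylsilyl)oxy]-5-methyloxolan-2-yl}-N-methoxy-N-methylpenta-2,4-dienamide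
Product: 28 methyl 2-{(3E,5E)-6-[(2S,3R,5R)-3-[(tert-butyldimethylsilyl)oxy]-5-methyloxolan-2-yl]-2-oxohexa-3,5-dien-1-yl}-3-chloro-4,6-bis[(triisopropylsilyl)oxy]benzoate, via benzylic lithium compound 27 (not isolated)
Conditions: 14 (1.5 equiv), LiN(iPr)2 (1.5 equiv), THF, −78 °C; then 26, −78 °C; AcOH quench
Reagents that add atoms: lithium diisopropylamide, [Li]N(C(C)C)C(C)C (its lithium is found only in 27)
Why: Lateral lithiation of the o-toluate gives the ester-stabilized anion 27 (no silyloxy group stands ortho to the carbanion and no free amide base is left to deprotonate 26), and its acylation by the N-methoxy-N-methylamide, a pairing known for chlorinated resorcylate toluates and α,β-unsaturated amides of this type, takes place at the lithium-chelated carbonyl group and stops at the ketone, forming C3–C4 without touching the E,E-diene or the oxolane centres.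

**Step 16**
Reactants: 28 methyl 2-{(3E,5E)-6-[(2S,3R,5R)-3-[(tert-butyldimethylsilyl)oxy]-5-methyloxolan-2-yl]-2-oxohexa-3,5-dien-1-yl}-3-chloro-4,6-bis[(triisopropylsilyl)oxy]benzoate
Product: 29 3-{(1E,3E)-4-[(2S,3R,5R)-3-[(tert-butyldimethylsilyl)oxy]-5-methyloxolan-2-yl]buta-1,3-dien-1-yl}-5-chloro-6,8-bis[(triisopropylsilyl)oxy]-1H-isochromen-1-one
Conditions: DBU, 4 Å molecular sieves, PhMe, 60 °C
Reagents that add atoms: none
Why: Base-mediated enol lactonization: the doubly activated C4 methylene is the most acidic site, its enolate oxygen attacks the neighbouring methyl ester in a 6-exo-trig closure (C1–O2 bond), and loss of methanol, taken up by the sieves, gives the aromatic 2-benzopyran-1-one of ring B with the diene geometry intact.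

**Step 17**
Reactants: 29 3-{(1E,3E)-4-[(2S,3R,5R)-3-[(tert-butyldimethylsilyl)oxy]-5-methyloxolan-2-yl]buta-1,3-dien-1-yl}-5-chloro-6,8-bis[(triisopropylsilyl)oxy]-1H-isochromen-1-one
Product: 30 5-chloro-6,8-dihydroxy-3-{(1E,3E)-4-[(2S,3R,5R)-3-hydroxy-5-methyloxolan-2-yl]buta-1,3-dien-1-yl}-1H-isochromen-1-one (CNP0086741.5)
Conditions: Bu4NF, AcOH, THF, 0 °C → rt
Reagents that add atoms: none
Why: Fluoride-induced global desilylation removes both aryl TIPS ethers and the secondary TBS ether, and the acetic acid buffer keeps the medium close to neutral, so neither the lactone nor the acid-sensitive dienylic C2–O bond of the oxolane is put at risk.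

**Compound list**
1 | 2,3-butanedione | CC(=O)C(C)=O | starting material
2 | methyl (triphenylphosphoranylidene)acetate | COC(=O)C=P(c1ccccc1)(c1ccccc1)c1ccccc1 | starting material
3 | methyl (E)-3-methyl-4-oxopent-2-enoate | COC(=O)/C=C(\C)C(C)=O | intermediate
4 | methyl (E)-7,7,7-trifluoro-3-methyl-4,6-dioxohept-2-enoate (trifluoroacetyl ketone, formed in situ) | COC(=O)/C=C(\C)C(=O)CC(=O)C(F)(F)F | intermediate
5 | methyl (E)-5-diazo-3-methyl-4-oxopent-2-enoate | COC(=O)/C=C(\C)C(=O)C=[N+]=[N-] | intermediate
6 | ethoxyacetylene | CCOC#C | starting material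
7 | methyl (E)-3-methyl-5-oxopenta-2,4-dienoate (vinylketene, formed in situ) | COC(=O)/C=C(\C)C=C=O | intermediate
8 | methyl (E)-3-(2-ethoxy-4-oxocyclobut-2-en-1-yl)but-2-enoate (racemic vinylcyclobutenone, formed in situ) | COC(=O)/C=C(\C)C1C(OCC)=CC1=O | intermediate
9 | methyl (2E,4E)-5-ethoxy-3-methyl-7-oxohepta-2,4,6-trienoate (dienylketene, formed in situ) | COC(=O)/C=C(\C)/C=C(OCC)\C=C=O | intermediate
10 | methyl 4-ethoxy-2-methyl-6-oxocyclohexa-2,4-diene-1-carboxylate (racemic cyclohexadienone, formed in situ) | COC(=O)C1C(C)=CC(OCC)=CC1=O | intermediate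
11 | methyl 4-ethoxy-2-hydroxy-6-methylbenzoate | CCOc1cc(C)c(C(=O)OC)c(O)c1 | intermediate
12 | methyl 3-chloro-4-ethoxy-6-hydroxy-2-methylbenzoate | CCOc1cc(O)c(C(=O)OC)c(C)c1Cl | intermediate
13 | methyl 3-chloro-4,6-dihydroxy-2-methylbenzoate | COC(=O)c1c(O)cc(O)c(Cl)c1C | intermediate
14 | methyl 3-chloro-2-methyl-4,6-bis[(triisopropylsilyl)oxy]benzoate | COC(=O)c1c(C)c(Cl)c(O[Si](C(C)C)(C(C)C)C(C)C)cc1O[Si](C(C)C)(C(C)C)C(C)C | intermediate
15 | 2-deoxy-L-ribose, (3R,4S)-3,4,5-trihydroxypentanal | O=CC[C@@H](O)[C@@H](O)CO | starting material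
16 | (4R,5S)-4-hydroxy-5-(hydroxymethyl)oxolan-2-one | O=C1C[C@@H](O)[C@H](CO)O1 | intermediate
17 | (4R,5S)-4-[(tert-butyldimethylsilyl)oxy]-5-{[(tert-butyldimethylsilyl)oxy]methyl}oxolan-2-one | O=C1C[C@@H](O[Si](C)(C)C(C)(C)C)[C@H](CO[Si](C)(C)C(C)(C)C)O1 | intermediate
18 | (4R,5S)-4-[(tert-butyldimethylsilyl)oxy]-5-{[(tert-butyldimethylsilyl)oxy]methyl}-2-methyloxolan-2-ol (mixture at C2) | CC1(O)C[C@@H](O[Si](C)(C)C(C)(C)C)[C@H](CO[Si](C)(C)C(C)(C)C)O1 | intermediate
19 | (2S,3R)-3-[(tert-butyldimethylsilyl)oxy]-2-{[(tert-butyldimethylsilyl)oxy]methyl}-5-methyl-3,4-dihydro-2H-furan-1-ium (oxocarbenium ion, formed in situ) | CC=1C[C@@H](O[Si](C)(C)C(C)(C)C)[C@H](CO[Si](C)(C)C(C)(C)C)[O+]=1 | intermediate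
20 | (2S,3R,5R)-3-[(tert-butyldimethylsilyl)oxy]-2-{[(tert-butyldimethylsilyl)oxy]methyl}-5-methyloxolane | C[C@@H]1C[C@@H](O[Si](C)(C)C(C)(C)C)[C@H](CO[Si](C)(C)C(C)(C)C)O1 | intermediate
21 | {(2S,3R,5R)-3-[(tert-butyldimethylsilyl)oxy]-5-methyloxolan-2-yl}methanol | C[C@@H]1C[C@@H](O[Si](C)(C)C(C)(C)C)[C@H](CO)O1 | intermediate
22 | (2R,3R,5R)-3-[(tert-butyldimethylsilyl)oxy]-5-methyloxolane-2-carbaldehyde | C[C@@H]1C[C@@H](O[Si](C)(C)C(C)(C)C)[C@H](C=O)O1 | intermediate
23 | (triphenylphosphoranylidene)acetaldehyde | O=CC=P(c1ccccc1)(c1ccccc1)c1ccccc1 | starting material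
24 | (E)-3-{(2S,3R,5R)-3-[(tert-butyldimethylsilyl)oxy]-5-methyloxolan-2-yl}prop-2-enal | C[C@@H]1C[C@@H](O[Si](C)(C)C(C)(C)C)[C@H](/C=C/C=O)O1 | intermediate
25 | diethyl {2-[methoxy(methyl)amino]-2-oxoethyl}phosphonate | CCOP(=O)(CC(=O)N(C)OC)OCC | starting material
26 | (2E,4E)-5-{(2S,3R,5R)-3-[(tert-butyldimethylsilyl)oxy]-5-methyloxolan-2-yl}-N-methoxy-N-methylpenta-2,4-dienamide | C[C@@H]1C[C@@H](O[Si](C)(C)C(C)(C)C)[C@H](/C=C/C=C/C(=O)N(C)OC)O1 | intermediate
27 | {2-chloro-6-(methoxycarbonyl)-3,5-bis[(triisopropylsilyl)oxy]phenyl}methyllithium (formed in situ) | [Li]Cc1c(Cl)c(O[Si](C(C)C)(C(C)C)C(C)C)cc(O[Si](C(C)C)(C(C)C)C(C)C)c1C(=O)OC | intermediate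
28 | methyl 2-{(3E,5E)-6-[(2S,3R,5R)-3-[(tert-butyldimethylsilyl)oxy]-5-methyloxolan-2-yl]-2-oxohexa-3,5-dien-1-yl}-3-chloro-4,6-bis[(triisopropylsilyl)oxy]benzoate | C[C@@H]1C[C@@H](O[Si](C)(C)C(C)(C)C)[C@H](/C=C/C=C/C(=O)Cc2c(Cl)c(O[Si](C(C)C)(C(C)C)C(C)C)cc(O[Si](C(C)C)(C(C)C)C(C)C)c2C(=O)OC)O1 | intermediate
29 | 3-{(1E,3E)-4-[(2S,3R,5R)-3-[(tert-butyldimethylsilyl)oxy]-5-methyloxolan-2-yl]buta-1,3-dien-1-yl}-5-chloro-6,8-bis[(triisopropylsilyl)oxy]-1H-isochromen-1-one | C[C@@H]1C[C@@H](O[Si](C)(C)C(C)(C)C)[C@H](/C=C/C=C/c2cc3c(Cl)c(O[Si](C(C)C)(C(C)C)C(C)C)cc(O[Si](C(C)C)(C(C)C)C(C)C)c3c(=O)o2)O1 | intermediate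
30 | 5-chloro-6,8-dihydroxy-3-{(1E,3E)-4-[(2S,3R,5R)-3-hydroxy-5-methyloxolan-2-yl]buta-1,3-dien-1-yl}-1H-isochromen-1-one | C[C@@H]1C[C@@H](O)[C@H](/C=C/C=C/c2cc3c(Cl)c(O)cc(O)c3c(=O)o2)O1 | target

**Step count**
- Total step count: 17.
- Longest linear sequence: 11 steps (steps 7–17, from 2-deoxy-L-ribose 15). The arene branch (steps 1–6) joins at step 15.

**Steps most likely to fail**

**Step 3.**
- What may go wrong: the enoate may isomerize from E to Z under irradiation, after which the Z vinylketene can close onto its own ester carbonyl instead of meeting the alkyne. The diazo group of one molecule may add as a dipole to the doubly activated alkene of another before photolysis. The accumulating phenol may screen the light.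
- Fallback: the same ketene is made without light and without a diazo compound. The fallback sets out from ethoxyacetylene 6. Its partner comes from commercial dimethyl (E)-3-methylpent-2-enedioate F1, which is half-saponified (KOH, 1 equiv, MeOH, then acid) at the unconjugated ester to (E)-5-methoxy-3-methyl-5-oxopent-3-enoic acid F2. This acid is converted with (COCl)2 and catalytic DMF into methyl (E)-5-chloro-3-methyl-5-oxopent-2-enoate F3.
- Slow addition of F3 to Et3N and 6 in toluene (rt, then 80 °C) should dehydrochlorinate it at the doubly activated methylene to vinylketene 7. The regioisomeric half ester would give the same ketene by 1,4-elimination.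
- The thermal cascade then runs through 8, 9 and 10 and comes back to the route at 11.

**Step 15.**
- What may go wrong: the soft benzylic anion may add in a conjugate (1,4 or 1,6) sense to the dienamide, the first stage of a Staunton–Weinreb annulation. Proton transfer from the vinylogously acidic oxolane C2–H may quench the anion and open the way to loss of the C3 silyloxy group.
- Fallback: the C3–C4 bond is made with a partner that has no conjugated acceptor, and the diene is completed by olefination. The fallback sets out from 14, which is lithiated to 27 as before.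
- Anion 27 is acylated with commercial 2-chloro-N-methoxy-N-methylacetamide (THF, −78 °C) to methyl 3-chloro-2-(3-chloro-2-oxopropyl)-4,6-bis[(triisopropylsilyl)oxy]benzoate F4.
- Catalytic camphorsulfonic acid in toluene at 80 °C closes ring B to 5-chloro-3-(chloromethyl)-6,8-bis[(triisopropylsilyl)oxy]-1H-isochromen-1-one F5. The acid route avoids Favorskii-type reactions of the chloroketone.
- A Michaelis–Arbuzov reaction (P(OEt)3, catalytic NaI, 110 °C) gives diethyl ({5-chloro-1-oxo-6,8-bis[(triisopropylsilyl)oxy]-1H-isochromen-3-yl}methyl)phosphonate F6.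
- Deprotonation with LiN(SiMe3)2 (THF, −78 °C) and Horner–Wadsworth–Emmons reaction with enal 24 should form C1'=C2' with E geometry, as for 2-pyranon-6-ylmethyl phosphonates. The fallback comes back to the route at 29, so steps 14 and 16 are no longer needed.

**Step 2.**
- What may go wrong: the lithium enolate may add in Michael fashion to enone ester 3 that has not yet been deprotonated, giving oligomers. Deprotonation may compete at the C3 methyl group, which is γ to the ester. The product may slowly add to itself on storage.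
- Fallback: a neutral enol derivative replaces the lithium enolate. The fallback sets out from 3. Soft enolization (Me3SiOTf, Et3N, CH2Cl2, 0 °C) gives methyl (E)-3-methyl-4-[(trimethylsilyl)oxy]penta-2,4-dienoate F7.
- N-Bromosuccinimide (THF, −78 → 0 °C) converts F7 into methyl (E)-5-bromo-3-methyl-4-oxopent-2-enoate F8.
- N,N'-Ditosylhydrazine with DBU (THF, 0 °C) replaces bromide by nitrogen and expels two sulfinate units. The fallback comes back to the route at 5.

**Further compounds**
F1 | step 3 | dimethyl (E)-3-methylpent-2-enedioate (commercial dimethyl 3-methylglutaconate, E isomer) | COC(=O)/C=C(\C)CC(=O)OC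
F2 | step 3 | (E)-5-methoxy-3-methyl-5-oxopent-3-enoic acid | COC(=O)/C=C(\C)CC(=O)O
F3 | step 3 | methyl (E)-5-chloro-3-methyl-5-oxopent-2-enoate | COC(=O)/C=C(\C)CC(=O)Cl
F4 | step 15 | methyl 3-chloro-2-(3-chloro-2-oxopropyl)-4,6-bis[(triisopropylsilyl)oxy]benzoate | COC(=O)c1c(CC(=O)CCl)c(Cl)c(O[Si](C(C)C)(C(C)C)C(C)C)cc1O[Si](C(C)C)(C(C)C)C(C)C
F5 | step 15 | 5-chloro-3-(chloromethyl)-6,8-bis[(triisopropylsilyl)oxy]-1H-isochromen-1-one | ClCc1cc2c(Cl)c(O[Si](C(C)C)(C(C)C)C(C)C)cc(O[Si](C(C)C)(C(C)C)C(C)C)c2c(=O)o1
F6 | step 15 | diethyl ({5-chloro-1-oxo-6,8-bis[(triisopropylsilyl)oxy]-1H-isochromen-3-yl}methyl)phosphonate | CCOP(=O)(Cc1cc2c(Cl)c(O[Si](C(C)C)(C(C)C)C(C)C)cc(O[Si](C(C)C)(C(C)C)C(C)C)c2c(=O)o1)OCC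
F7 | step 2 | methyl (E)-3-methyl-4-[(trimethylsilyl)oxy]penta-2,4-dienoate | COC(=O)/C=C(\C)C(=C)O[Si](C)(C)C
F8 | step 2 | methyl (E)-5-bromo-3-methyl-4-oxopent-2-enoate | COC(=O)/C=C(\C)C(=O)CBr
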